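**Plan**

1. The target is 5-hydroxy-7-methoxy-2-methylchromone (pyranone ring A, benzene ring B) joined through a CH2 bridge from its C6 to C5 of (3R)-6,8-dihydroxy-3,7-dimethylisochroman-1-one (benzene ring C, lactone ring D; the locants C1–C8a used below belong to this half).
2. Retrosynthetic cuts, in order: the bridge CH2–C5 bond; the two phenol ethers and a temporary C4–CO2H bond; in ring D the C3–C4 bond together with the O2–C1 ester bond; finally the anhydride back to the toluate methyl of atraric acid.
3. The enabling feature is that C3, the only stereocentre, lies between the two ring D bonds, so ring D is acetaldehyde inserted across the enolisable C4 and the aroyl carbon C1 of a homophthalic anhydride.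
4. Forward: ring C is bought fully substituted as atraric acid, its ortho methyl is carboxylated and the diacid closed to the anhydride, the aldol–lactonisation closes ring D, then decarboxylation and demethylation follow.
5. Rings A and B come preformed from 5,7-dihydroxy-2-methylchromone (7-O-methylation, C6 iodination, hydroxymethylation), and the two halves are joined last by Friedel–Crafts benzylation at C5.
6. Stereochemistry: C3 (R) is set by a cinchona squaramide catalyst in the aldol–lactonisation; the C4 centre formed alongside is erased by decarboxylation and no later step touches C3.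

Key step: step 5

Assumption: the quinidine-derived squaramide of step 5 is taken to deliver the (3R) series with acetaldehyde; should the sense of induction prove opposite, its quinine-derived pseudoenantiomer is used under the same conditions.

**Route**

Step 1
Reactants: 1 atraric acid (methyl 2,4-dihydroxy-3,6-dimethylbenzoate)
Product: 2 methyl 2,4-dimethoxy-3,6-dimethylbenzoate
Conditions: MeI (3 equiv), K2CO3 (3 equiv), DMF, 60 °C
Reagents that add atoms: iodomethane, CI
Why: Williamson ether synthesis in which both phenoxides are methylated by SN2 on iodomethane, the hydrogen-bonded and flanked 2-OH being forced by excess reagent in warm DMF while carbonate leaves the methyl ester intact.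

Step 2
Reactants: 2 methyl 2,4-dimethoxy-3,6-dimethylbenzoate
Product: 4 2-[3,5-dimethoxy-2-(methoxycarbonyl)-4-methylphenyl]acetic acid, via laterally lithiated toluate 3 (not isolated)
Conditions: LiN(i-Pr)2 (1.3 equiv), THF, −78 °C; CO2 (gas, excess), −78 °C → rt; aq. HCl
Reagents that add atoms: carbon dioxide, O=C=O
Why: Lateral lithiation of an ortho-toluate followed by carboxylation, selective because only the methyl group ortho to the ester gives an ester-stabilised benzylic anion (the methyl between the two methoxy groups is not acidified) and the hindered amide base does not add to the di-ortho-substituted ester.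

Step 3
Reactants: 4 2-[3,5-dimethoxy-2-(methoxycarbonyl)-4-methylphenyl]acetic acid
Product: 5 6-(carboxymethyl)-2,4-dimethoxy-3-methylbenzoic acid
Conditions: KOH (10 equiv), EtOH/H2O 1:1, reflux; then aq. HCl, 0 °C
Reagents that add atoms: potassium hydroxide, [K+].[OH-]
Why: Saponification (acyl–oxygen cleavage by hydroxide) of a hindered methyl benzoate, slow but dependable with excess hot alkali, the aryl methyl ethers and the arylacetate being inert and cold acidification avoiding protodecarboxylation of the electron-rich benzoic acid.

Step 4
Reactants: 5 6-(carboxymethyl)-2,4-dimethoxy-3-methylbenzoic acid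
Product: 6 6,8-dimethoxy-7-methylisochromane-1,3-dione
Conditions: Ac2O (3 equiv), toluene, 100 °C; crystallisation
Reagents that add atoms: none
Why: Cyclodehydration of a homophthalic acid to its six-membered cyclic anhydride with acetic anhydride as dehydrating agent, the standard preparation of homophthalic anhydrides, run without base so that C4 acylation or self-condensation of the enolisable anhydride is not triggered.

Step 5
Reactants: 6 6,8-dimethoxy-7-methylisochromane-1,3-dione; 7 acetaldehyde
Product: 9 (3R,4S)-6,8-dimethoxy-3,7-dimethyl-1-oxoisochromane-4-carboxylic acid (trans), via anhydride aldol adduct 8 (not isolated)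
Conditions: 3-{[3,5-bis(trifluoromethyl)phenyl]amino}-4-{[(9R)-6′-methoxycinchonan-9-yl]amino}cyclobut-3-ene-1,2-dione (10 mol%), MeCHO (5 equiv, freshly distilled), MTBE, −30 °C, sealed vessel; aq. HCl wash, NaHCO3 extraction, re-acidification, crystallisation
Reagents that add atoms: none
Why: The quinuclidine nitrogen of the catalyst deprotonates 6 at C4 and pairs with the resulting enolate while the squaramide N–H groups bind acetaldehyde; C4 adds to the aldehyde carbon (C4–C3 bond) to give alkoxide 8, whose oxygen attacks the aroyl carbonyl C1 and releases the other acyl group as the C4 carboxylic acid (O2–C1 bond). The closest known reaction type is the cinchona squaramide-catalysed enantioselective formal cycloaddition (Tamura-type aldol–lactonisation) of homophthalic anhydrides with aldehydes, documented for aromatic and for enolisable aliphatic aldehydes. Ring D closes by 6-exo-trig acyl substitution at C1, the alternative attack on the second anhydride carbonyl being a disfavoured four-membered closure. C3 is set (R) by the catalyst, which presents one enantiotopic face of the hydrogen-bonded aldehyde to the ion-paired enolate; C4 should emerge mainly trans to the C3 methyl (4S) from the addition, and it is destroyed in step 6. The step needs cross-aldol chemoselectivity and aldehyde-face selectivity: the former is secured in the substrate by the high acidity of C4 (benzylic and α to an anhydride carbonyl), which keeps the amine engaged as the enolate ion pair instead of enolising acetaldehyde, helped by low temperature and excess aldehyde, whereas the latter rests on the catalyst because 6 has no stereocentre. Because a cis by-product could carry C3 in lower or opposite purity, only the crystallised trans acid is taken into the decarboxylation.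

Step 6
Reactants: 9 (3R,4S)-6,8-dimethoxy-3,7-dimethyl-1-oxoisochromane-4-carboxylic acid
Product: 11 (3R)-6,8-dimethoxy-3,7-dimethylisochroman-1-one, via Barton ester 10 (not isolated)
Conditions: N-hydroxypyridine-2-thione (1.1 equiv), N,N′-dicyclohexylcarbodiimide (1.1 equiv), CH2Cl2, 0 °C, dark; then t-BuSH (10 equiv), toluene, visible light (tungsten lamp), rt
Reagents that add atoms: none
Why: Barton reductive decarboxylation, in which the carbodiimide couples the acid to the thiohydroxamic acid without added base (limiting β-elimination of the lactone carboxylate), light cleaves the N–O bond, the acyloxy radical loses CO2 to a benzylic C4 radical and this abstracts hydrogen from the thiol, C3 not being involved and keeping its configuration.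

Step 7
Reactants: 11 (3R)-6,8-dimethoxy-3,7-dimethylisochroman-1-one
Product: 12 (3R)-6,8-dihydroxy-3,7-dimethylisochroman-1-one
Conditions: BBr3 (5 equiv), CH2Cl2, −78 °C → rt; ice/H2O
Reagents that add atoms: none
Why: Boron tribromide cleavage of aryl methyl ethers, well precedented for 6,8-dimethoxy-3-methylisochroman-1-ones, the peri 8-OMe being cleaved first with chelation to the lactone carbonyl and excess reagent removing the 6-OMe, while the lactone and its secondary C3–O bond are expected to survive at or below room temperature.

Step 8
Reactants: 13 5,7-dihydroxy-2-methylchromone (noreugenin)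
Product: 14 5-hydroxy-7-methoxy-2-methylchromone (eugenin)
Conditions: MeI (1.1 equiv), K2CO3 (1.2 equiv), acetone, reflux
Reagents that add atoms: iodomethane, CI
Why: Selective Williamson methylation, since the 5-OH is locked in a hydrogen bond to the C4 carbonyl and is far less acidic and nucleophilic than the 7-OH, so that one equivalent of iodomethane with carbonate should methylate O7 only.

Step 9
Reactants: 14 5-hydroxy-7-methoxy-2-methylchromone
Product: 15 5-hydroxy-6-iodo-7-methoxy-2-methylchromone
Conditions: BnMe3N·ICl2 (1.05 equiv), CaCO3 (1.5 equiv), CH2Cl2/MeOH 5:2, rt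
Reagents that add atoms: benzyltrimethylammonium dichloroiodate, C[N+](C)(C)Cc1ccccc1.Cl[I-]Cl
Why: Electrophilic aromatic iodination with a dichloroiodate salt, a reagent known to iodinate 5-hydroxy-7-alkoxy-chromones and -flavones ortho to the free chelated hydroxyl (C6) and not at C8, with CaCO3 scavenging the HCl formed.

Step 10
Reactants: 15 5-hydroxy-6-iodo-7-methoxy-2-methylchromone
Product: 16 5-hydroxy-6-(hydroxymethyl)-7-methoxy-2-methylchromone
Conditions: Bu3SnCH2OH (1.5 equiv), Pd(PPh3)4 (5 mol%), 1,4-dioxane, 100 °C
Reagents that add atoms: (tributylstannyl)methanol, CCCC[Sn](CCCC)(CCCC)CO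
Why: Migita–Kosugi–Stille hydroxymethylation, in which zerovalent palladium inserts into the C–I bond, the α-oxygenated hydroxymethyl group transfers from tin in preference to butyl and reductive elimination gives the benzylic alcohol, the chelated phenol and the pyranone being tolerated under these neutral conditions.

Step 11
Reactants: 12 (3R)-6,8-dihydroxy-3,7-dimethylisochroman-1-one (1.5 equiv); 16 5-hydroxy-6-(hydroxymethyl)-7-methoxy-2-methylchromone
Product: 18 5-hydroxy-6-{[(3R)-6,8-dihydroxy-3,7-dimethyl-1-oxoisochroman-5-yl]methyl}-7-methoxy-2-methyl-4H-chromen-4-one (CNP0180307.1), via ortho-quinone methide 17 (not isolated)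
Conditions: p-toluenesulfonic acid monohydrate (10 mol%), 1,1,1,3,3,3-hexafluoropropan-2-ol, rt → 40 °C, slow addition of 16 to 12
Reagents that add atoms: none
Why: Dehydrative Friedel–Crafts benzylation through an ortho-quinone methide, in which acid ionises the benzylic alcohol of 16 (assisted by the ortho 5-OH, the ortho 7-OMe and the para ring oxygen) and the electrophile is captured by C5 of 12, the only unsubstituted ring carbon and one that is ortho to the 6-OH and para to the 8-OH, the remote C3 stereocentre being untouched.

**Compound list**

1 | atraric acid (methyl 2,4-dihydroxy-3,6-dimethylbenzoate) | COC(=O)c1c(C)cc(O)c(C)c1O | starting material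
2 | methyl 2,4-dimethoxy-3,6-dimethylbenzoate | COC(=O)c1c(C)cc(OC)c(C)c1OC | intermediate
3 | laterally lithiated toluate, [3,5-dimethoxy-2-(methoxycarbonyl)-4-methylbenzyl]lithium (formed in situ) | COC(=O)c1c(C[Li])cc(OC)c(C)c1OC | intermediate
4 | 2-[3,5-dimethoxy-2-(methoxycarbonyl)-4-methylphenyl]acetic acid | COC(=O)c1c(CC(=O)O)cc(OC)c(C)c1OC | intermediate
5 | 6-(carboxymethyl)-2,4-dimethoxy-3-methylbenzoic acid | COc1cc(CC(=O)O)c(C(=O)O)c(OC)c1C | intermediate
6 | 6,8-dimethoxy-7-methylisochromane-1,3-dione | COc1cc2CC(=O)OC(=O)c2c(OC)c1C | intermediate
7 | acetaldehyde | CC=O | starting material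
8 | anhydride aldol adduct, (4S)-4-[(1R)-1-hydroxyethyl]-6,8-dimethoxy-7-methylisochromane-1,3-dione (formed in situ as its ammonium alkoxide) | COc1cc2c(c(OC)c1C)C(=O)OC(=O)[C@@H]2[C@@H](C)O | intermediate
9 | (3R,4S)-6,8-dimethoxy-3,7-dimethyl-1-oxoisochromane-4-carboxylic acid (trans) | COc1cc2c(c(OC)c1C)C(=O)O[C@H](C)[C@H]2C(=O)O | intermediate
10 | Barton ester, 2-thioxopyridin-1(2H)-yl (3R,4S)-6,8-dimethoxy-3,7-dimethyl-1-oxoisochromane-4-carboxylate (formed in situ) | COc1cc2c(c(OC)c1C)C(=O)O[C@H](C)[C@H]2C(=O)On1ccccc1=S | intermediate
11 | (3R)-6,8-dimethoxy-3,7-dimethylisochroman-1-one | COc1cc2C[C@@H](C)OC(=O)c2c(OC)c1C | intermediate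
12 | (3R)-6,8-dihydroxy-3,7-dimethylisochroman-1-one | Cc1c(O)cc2C[C@@H](C)OC(=O)c2c1O | intermediate
13 | 5,7-dihydroxy-2-methylchromone (noreugenin) | Cc1cc(=O)c2c(O)cc(O)cc2o1 | starting material
14 | 5-hydroxy-7-methoxy-2-methylchromone (eugenin) | COc1cc(O)c2c(c1)oc(C)cc2=O | intermediate
15 | 5-hydroxy-6-iodo-7-methoxy-2-methylchromone | COc1cc2oc(C)cc(=O)c2c(O)c1I | intermediate
16 | 5-hydroxy-6-(hydroxymethyl)-7-methoxy-2-methylchromone | COc1cc2oc(C)cc(=O)c2c(O)c1CO | intermediate
17 | ortho-quinone methide, 7-methoxy-2-methyl-6-methylidene-4H-chromene-4,5(6H)-dione (formed in situ) | C=C1C(OC)=CC2=C(C1=O)C(=O)C=C(C)O2 | intermediate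
18 | 5-hydroxy-6-{[(3R)-6,8-dihydroxy-3,7-dimethyl-1-oxoisochroman-5-yl]methyl}-7-methoxy-2-methyl-4H-chromen-4-one (CNP0180307.1) | COc1cc2oc(C)cc(=O)c2c(O)c1Cc1c(O)c(C)c(O)c2c1C[C@@H](C)OC2=O | target

**Step count and risks**

Total step count: 11. Longest linear sequence: 8 steps (steps 1–7, then step 11); the chromone branch (steps 8–10) joins at step 11.

Steps most likely to fail:

1. Step 5. The small aldehyde may be bound with insufficient facial discrimination, and amine-promoted self-aldolisation of acetaldehyde may outrun addition of the electron-rich, less acidic enolate, so that enantiopurity and conversion both suffer. Fallback, setting out from 2 and rejoining the route at 11: the lithiated toluate 3, generated as in step 2, is acylated with N-methoxy-N-methylacetamide to give methyl 2,4-dimethoxy-3-methyl-6-(2-oxopropyl)benzoate F1. The methyl ketone is then reduced by the (R)-selective, NADPH-dependent alcohol dehydrogenase from Lactobacillus kefir (isopropanol as terminal reductant) to methyl 6-[(2R)-2-hydroxypropyl]-2,4-dimethoxy-3-methylbenzoate F2. Catalytic p-toluenesulfonic acid in warm toluene closes the lactone with loss of methanol to give 11, so steps 3 to 6 are bypassed.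

2. Step 11. The ionised hydroxymethyl chromone may be consumed by self-condensation through its own C8 or by O-alkylation faster than it is intercepted by C5 of 12, leading to oligomers instead of the cross-coupled diarylmethane. Fallback, setting out from 16 (with 12) and rejoining at 18: 16 is oxidised with MnO2 in CH2Cl2 to 5-hydroxy-7-methoxy-2-methyl-4-oxo-4H-chromene-6-carbaldehyde F3, which cannot ionise on its own. Treated with 12, CF3CO2H and Et3SiH in CH2Cl2, F3 undergoes reductive Friedel–Crafts alkylation (hydroxyalkylation at C5 of 12, ionisation of the diarylcarbinol, hydride capture) to give 18 directly.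

3. Step 6. During activation the acidic C4–H of the thiohydroxamate ester may trigger β-elimination of the lactone carboxylate (ring opening), or the stabilised benzylic radical may be trapped at the thiocarbonyl sulfur instead of abstracting hydrogen. Fallback, setting out from 9 and rejoining at 11: direct photoredox hydrodecarboxylation of the free acid with 9-mesityl-10-methylacridinium tetrafluoroborate (5 mol%), PhSSPh (10 mol%) and catalytic i-Pr2NEt in 2,2,2-trifluoroethanol under blue light. The carboxylate is oxidised by the excited acridinium, CO2 is lost and the benzylic radical is reduced by thiophenol formed in situ, so no activated ester is needed and no new compound arises (F0).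

**Further compounds**

F1 | step 5 | methyl 2,4-dimethoxy-3-methyl-6-(2-oxopropyl)benzoate | COC(=O)c1c(CC(C)=O)cc(OC)c(C)c1OC
F2 | step 5 | methyl 6-[(2R)-2-hydroxypropyl]-2,4-dimethoxy-3-methylbenzoate | COC(=O)c1c(C[C@@H](C)O)cc(OC)c(C)c1OC
F3 | step 11 | 5-hydroxy-7-methoxy-2-methyl-4-oxo-4H-chromene-6-carbaldehyde | COc1cc2oc(C)cc(=O)c2c(O)c1C=O
F0 | step 6 | none | none
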